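## Structural features

The target is a spiro[5.5]undecane (chamigrene skeleton) whose rings share only the quaternary carbon C6. Ring A is C1 (methyl, double bond to C2), C2, C3 (OH), C4 (Br), C5 (gem-dimethyl), C6; ring B is C6, C7, C8, C9 (methyl, double bond to C10), C10 (Br), C11. C6 lies between quaternary C5 and sp2 C1, and it is stereogenic only because the C9=C10 bromoalkene makes the C7 and C11 arms of ring B different, a difference that starts two bonds away. C3 and C4 are adjacent stereocentres with hydroxyl and bromine trans, and C4 is tied to C6 through C5, with bromine on the ring A face that carries C11. The fragile groups are the allylic alcohol (ionisation), the trans bromohydrin (epoxide closure under base), the neopentyl-type secondary bromide and the tetrasubstituted alkenyl bromide (oxidative addition, metal–halogen exchange). The real difficulty is threefold: the C5–C6 vicinal quaternary array with absolute control at C6, the relay of that remote asymmetry to C4, and the placing of bromine and methyl on defined carbons of ring B. The key step uses the bond from C6 to sp2 C1: an alkenylpalladium at C1 adds across a C6=C7 bond of a six-membered diene, which closes ring A, creates C6 and leaves a C9–C10 enol ether that marks C10 for bromine and C9 for methyl.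

## Logic of the disconnections

19 from 17 through 18 (C3–O). The C3–O bond is cut and re-formed with inversion. Hydride addition to the C3 ketone of 16 should come from the face away from the axial C5 methyl and so place the hydroxyl cis to bromine, whereas 19 needs it trans. The gain is that C3 follows from a dependable selectivity. The demand is SN2 substitution at an allylic carbon beside C4–Br without loss of the C4 hydrogen, and an ester cleavage that never frees an alkoxide next to the trans bromide.

17 from 16 (C3–H). Cutting C3–H restores the C3 carbonyl, which makes C4 acidic and its configuration adjustable. The forward step must be a 1,2-selective, cis-selective reduction that leaves two C–Br bonds alone.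

16 from 13 (C4–Br). The C4–Br bond is cut next to the carbonyl, where an enol derivative accepts electrophilic bromine. This removes the second ring A stereocentre and leaves C6 as the only one. The demand is regiocontrol (met through 14) and a C4 configuration tied to C6 (met by equilibrating 15 into 16).

13 from 12 (C7–H, C8–H). Two C–H bonds are removed to reveal a C7=C8 bond. With C8 sp2, the ring B ketone of 9 can enolise only toward C10, and this alkene is what the key step leaves behind. The demand is reduction of one cis-disubstituted alkene beside a trisubstituted enone, a tetrasubstituted bromoalkene and C–Br bonds.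

12 from 9 through 11 and 10 (C9–CH3, then C9–O sulfonate). The methyl is cut from C9, which simplifies the tetrasubstituted bromoalkene to an α-bromo ketone. The demand is coupling at C9–O in preference to C10–Br, and enolisation of the ring B ketone rather than the ring A ketone.

9 from 8 (C10–Br, C9=O). The C10–Br bond is cut and the C9 carbonyl is masked as a methyl enol ether, whose position distinguishes C10 from C8. The demand is bromination at C10 only.

8 from 7 (C1–C6). This strategic cut opens ring A, removes the only stereocentre and replaces the vicinal quaternary array by an achiral precursor. The demand is face selection at C6=C7 by a chiral catalyst, exo closure, and an iodide on C1 cis to the C3 carbonyl.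

7 from 6 (C1–I, C2–H) and 6 from 4 and 5 (C2–C3). Removing HI gives an ynone, and cutting C2–C3 gives an acyl donor and an alkynyl nucleophile. The demand is anti addition of HI and acylation without over-addition, both in the presence of an acid-labile enol ether.

4 from 2 (amide C–N) and 2 from 1 (four ring C–H bonds). The diene ring is traced to an anisole. The demand is that the enol ether survives isolation of an acid and its activation.

## Other disconnections considered

Alternative 1: The cut goes through C5–C6 and C4–Br and opens ring A to (E)-1-bromo-2-methyl-5-(6-methylhept-5-en-2-ylidene)cyclohex-1-ene A1.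
- Forward step: a vanadium bromoperoxidase with KBr and H2O2 would brominate the terminal C4=C5 alkene, C6 of the tetrasubstituted alkene would trap the C5 cation, and loss of the C2 proton would give the 3-deoxy compound A2.
- In favour: one operation makes ring A, the C5–C6 bond, C4–Br and the C6 centre. A chair-like closure ties C4 to C6 directly (E geometry puts C7 axial and bromine equatorial). The chosen plan has to rely on an equilibration in step 10 for this relay, so here the alternative is the better, as it is on step count to the skeleton.
- Against: geometric purity of A1 is itself a remote-differentiation problem, since the arms that define E and Z differ only at C9/C10. The absolute configuration would depend on how an enzyme handles a non-natural brominated triene, with attack on the other alkenes, water capture and exocyclic proton loss all open. C3 would then need allylic oxidation in competition with C8, C11 and the allylic methyl groups, after which the C3 question of the chosen plan returns unchanged.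
- Comparison: the Heck closure gives a connectivity fixed by the tether and C6 under catalyst control; the cationic route is shorter but none of its selectivities can be assured in advance.

Alternative 2: The cut removes C10 from ring B (C9–C10 and C10–C11) and leads to the spiro cyclopentene A3.
- Forward step: dibromocarbene (CHBr3, KOt-Bu) adds to C9=C11, and AgBF4-assisted opening of the three-membered ring with loss of one bromide gives an allyl cation that bromide captures at C11, giving A4.
- In favour: bromine arrives on C10 while methyl-bearing C9 stays olefinic, so the triflate-versus-bromide question of step 8 and the alkene reduction of step 9 disappear. For ring B this is equal or one step shorter, and the ring expansion is well founded mechanistically.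
- Against: A4 carries an extra allylic bromide at C11 that must be removed without allylic transposition and without touching C10–Br. Capture at tertiary C9 competes with capture at C11. KOt-Bu would enolise the ring A enone. The alkene of A3 is hindered by the adjacent quaternary C6.
- Comparison: C6 is not addressed, so an enantioselective entry to A3 is still needed, and the C3/C4 endgame is identical. Overall one three-step sequence is exchanged for another with no net gain.

Alternative 3: The cut is C6–C11 and opens ring B; the tertiary alcohol A6 would come from dihydro-β-ionone A5 and 1-bromovinyllithium.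
- Forward step: a confined chiral imidodiphosphorimidate Brønsted acid ionises racemic A6 to a 2-bromoallyl cation paired with the chiral anion, C6 of the tetrasubstituted ring alkene attacks the CH2 terminus C11, and the C1 cation loses the C2 proton to give A7.
- In favour: it is by far the shortest approach (two steps from a bulk terpenoid to the full skeleton with C9 methyl and C10 bromine in place). It is stereoconvergent from a racemate and needs neither palladium nor silver. On step economy it is clearly better, and after allylic oxidation at C3 it would join the chosen route at 13, so the endgame is equal.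
- Against: face selection at a tetrasubstituted alkene by a counter-anion, with a cation destabilised by bromine on its central carbon, has no close analogue. Protonation of the ring alkene, seven-membered closure through C1 and exocyclic proton loss all compete. Oxidation of A7 at C3 must discriminate among several allylic sites.
- Comparison: the Heck closure builds the same quaternary array by an insertion whose regiochemistry is fixed; the cationic closure is more direct, but its enantio-, regio- and elimination selectivities are all open.

Key step: step 5

Assumption: step 5 is written for the BINAP antipode that gives (6S)-8; the sense of induction cannot be derived from first principles. Locants in all names follow the atom numbering above; the C6 descriptor changes between 12, 13 and 14 only through priority changes, the spatial arrangement at C6 being the same from 8 to 19.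

Step 1
Reactants: 1 3-(4-methoxyphenyl)-3-methylbutanoic acid
Product: 2 3-(4-methoxycyclohexa-1,4-dien-1-yl)-3-methylbutanoic acid
Conditions: Li, NH3(l), THF, t-BuOH, −78 to −33 °C; NH4Cl; work-up at pH 6 (NaH2PO4), 0 °C
Reagents that add atoms: none
Why: Birch reduction of a 4-alkylanisole leaves the two double bonds on the donor-bearing carbons; the carboxylate forms at once and is not reduced, and the buffered work-up avoids hydrolysis of the enol ether.

Step 2
Reactants: 2 3-(4-methoxycyclohexa-1,4-dien-1-yl)-3-methylbutanoic acid
Product: 4 N-methoxy-3-(4-methoxycyclohexa-1,4-dien-1-yl)-N,3-dimethylbutanamide, via acyl imidazole 3 (not isolated)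
Conditions: 1,1'-carbonyldiimidazole, CH2Cl2, 0 °C to rt; then MeNH(OMe)·HCl, rt
Reagents that add atoms: N,O-dimethylhydroxylamine hydrochloride, CNOC.Cl
Why: Carbonyldiimidazole activates the acid without acid, and the liberated imidazole buffers the amine hydrochloride, so the enol ether never meets a strong acid; standard N-methoxy-N-methyl amide formation.

Step 3
Reactants: 4 N-methoxy-3-(4-methoxycyclohexa-1,4-dien-1-yl)-N,3-dimethylbutanamide; 5 1-propynylmagnesium bromide
Product: 6 6-(4-methoxycyclohexa-1,4-dien-1-yl)-6-methylhept-2-yn-4-one
Conditions: THF, 0 °C; cold sat. aq. NH4Cl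
Reagents that add atoms: none
Why: Alkynyl Grignard addition to an N-methoxy-N-methyl amide stops at the chelated tetrahedral adduct, which gives the ynone only on mild work-up, so no tertiary alcohol forms.

Step 4
Reactants: 6 6-(4-methoxycyclohexa-1,4-dien-1-yl)-6-methylhept-2-yn-4-one
Product: 7 (Z)-2-iodo-6-(4-methoxycyclohexa-1,4-dien-1-yl)-6-methylhept-2-en-4-one
Conditions: NaI (3 equiv), AcOH (3 equiv), MeCN, 0 °C to rt, dark; poured into cold aq. NaHCO3
Reagents that add atoms: sodium iodide, [Na+].[I-]
Why: Conjugate hydroiodination of an ynone: iodide adds to the β-carbon and the iodoallenol is protonated in plane on the side away from iodine (net anti addition), giving kinetically the Z isomer with iodine cis to the carbonyl. Limited AcOH in MeCN, low temperature and a bicarbonate quench keep the enol ether's exposure to acid short.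

Step 5
Reactants: 7 (Z)-2-iodo-6-(4-methoxycyclohexa-1,4-dien-1-yl)-6-methylhept-2-en-4-one
Product: 8 (6S)-9-methoxy-1,5,5-trimethylspiro[5.5]undeca-1,7,9-trien-3-one
Conditions: Pd2(dba)3 (5 mol %), BINAP (12 mol %, its enantiomer chosen for 6S), Ag3PO4 (2 equiv), DMA, 70 °C
Reagents that add atoms: none
Why: Zerovalent palladium bearing BINAP adds oxidatively to the C1–I bond, and Ag3PO4 removes iodide so that a cationic alkenylpalladium keeps both phosphorus atoms bound while the C6=C7 alkene coordinates. Syn migratory insertion joins C1 to C6 and puts palladium on C7, closing ring A in the 6-exo-trig mode; the 7-endo alternative would need a larger ring and would leave palladium on fully substituted C6. C6 is the only new stereocentre, and since 7 is achiral its configuration is decided by which enantiotopic face of C6=C7 the chiral diphosphine admits. The alkylpalladium at C7 has no hydrogen on quaternary C6, so syn β-hydride elimination can only take a C8 hydrogen, giving C7=C8 in conjugation with the untouched C9=C10 enol ether. Closure needs palladium and the C3 carbonyl cis on C1=C2, which the Z geometry supplies; if the alkenylpalladium isomerises, only the Z form cyclises. Insertion should outrun hydrogen transfer from the doubly allylic CH2 groups because it is an intramolecular six-membered closure, and the basic silver phosphate protects the enol ether. The closest known reaction type is the catalytic asymmetric intramolecular Heck cyclisation of aryl or alkenyl halides and triflates that forms all-carbon quaternary and spiro centres under silver-promoted cationic conditions.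

Step 6
Reactants: 8 (6S)-9-methoxy-1,5,5-trimethylspiro[5.5]undeca-1,7,9-trien-3-one
Product: 9 (6S)-10-bromo-1,5,5-trimethylspiro[5.5]undeca-1,7-diene-3,9-dione (both C10 epimers)
Conditions: NBS (1.05 equiv), NaHCO3, THF/H2O 4:1, 0 °C
Reagents that add atoms: N-bromosuccinimide, O=C1CCC(=O)N1Br; water, O
Why: A 2-alkoxy-1,3-diene is brominated at the enol ether β-carbon C10 because only that attack gives an oxygen-stabilised cation at C9; water then turns the oxocarbenium ion into the C9 ketone with loss of methanol. The ring A enone is far less nucleophilic, and the C10 configuration is irrelevant because C10 becomes sp2 in step 7.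

Step 7
Reactants: 9 (6S)-10-bromo-1,5,5-trimethylspiro[5.5]undeca-1,7-diene-3,9-dione
Product: 11 (6S)-10-bromo-1,5,5-trimethyl-3-oxospiro[5.5]undeca-1,7,9-trien-9-yl trifluoromethanesulfonate, via potassium bromodienolate 10 (not isolated)
Conditions: KN(SiMe3)2 (1.05 equiv), THF, −78 °C, 30 min; PhNTf2, −78 to 0 °C
Reagents that add atoms: N-phenylbis(trifluoromethanesulfonimide), O=S(=O)(N(c1ccccc1)S(=O)(=O)C(F)(F)F)C(F)(F)F
Why: The ring B ketone can enolise only toward C10 (C8 is sp2, C6 quaternary), and the C10 hydrogen, α to carbonyl and bromine, is the most acidic in the molecule, so standard enol triflate formation gives the C9=C10 bromoenol triflate with no regiochemical ambiguity and no Favorskii pathway. The hold at −78 °C lets any ring A enolate transfer its charge to this more stable enolate.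

Step 8
Reactants: 11 (6S)-10-bromo-1,5,5-trimethyl-3-oxospiro[5.5]undeca-1,7,9-trien-9-yl trifluoromethanesulfonate
Product: 12 (6S)-10-bromo-1,5,5,9-tetramethylspiro[5.5]undeca-1,7,9-trien-3-one
Conditions: MeZnCl (1.3 equiv), Pd(PPh3)4 (5 mol %), THF, rt to 40 °C
Reagents that add atoms: methylzinc chloride, C[Zn]Cl
Why: Negishi coupling: zerovalent palladium with PPh3 adds to alkenyl triflates much faster than to alkenyl bromides, so methyl is transferred to C9 only. MeZnCl does not add to the enone, and β-bromide elimination from the alkenylpalladium is impossible because it would give a cyclohexyne.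

Step 9
Reactants: 12 (6S)-10-bromo-1,5,5,9-tetramethylspiro[5.5]undeca-1,7,9-trien-3-one
Product: 13 (6R)-10-bromo-1,5,5,9-tetramethylspiro[5.5]undeca-1,9-dien-3-one
Conditions: KO2CN=NCO2K (excess, portions), AcOH, MeOH/CH2Cl2, 0 °C to rt
Reagents that add atoms: none
Why: Diimide reduction: concerted syn transfer of H2 is very sensitive to substitution, so the cis-disubstituted C7=C8 bond should react well before the trisubstituted enone C1=C2 and the tetrasubstituted C9=C10 bonds. C–Br bonds and the ketone are inert to diimide, unlike under catalytic hydrogenation.

Step 10
Reactants: 13 (6R)-10-bromo-1,5,5,9-tetramethylspiro[5.5]undeca-1,9-dien-3-one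
Product: 16 (4S,6S)-4,10-dibromo-1,5,5,9-tetramethylspiro[5.5]undeca-1,9-dien-3-one, via trimethylsilyl dienol ether 14 (not isolated), via C4-epimeric bromo ketone 15 (not isolated)
Conditions: LiN(SiMe3)2, Me3SiCl, THF, −78 °C; NBS, −78 to 0 °C; then DBU (0.2 equiv), CH2Cl2, rt
Reagents that add atoms: N-bromosuccinimide, O=C1CCC(=O)N1Br
Why: α'-Bromination of an enone through its silyl dienol ether: a hindered amide base deprotonates a 3-methylcyclohex-2-enone kinetically at C4, and NBS attacks the 2-silyloxy diene at C4, probably anti to the pseudoaxial C5 methyl, which gives mainly 15. C4–H is then acidic while no β-hydrogen (C5 quaternary) or α'-hydrogen (C2 sp2) exists, so DBU can only epimerise C4. 16 is expected to dominate at equilibrium because it alone holds bromine equatorial in the ring A half-chair that the spiro junction prefers (C1 methyl tilted toward sp2 C10 and away from the axial C8–H, making C7 pseudoaxial and C11 pseudoequatorial on ring A), whereas 15 must carry bromine axial and syn to C7 or adopt the worse half-chair.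

Step 11
Reactants: 16 (4S,6S)-4,10-dibromo-1,5,5,9-tetramethylspiro[5.5]undeca-1,9-dien-3-one
Product: 17 (3R,4S,6S)-4,10-dibromo-1,5,5,9-tetramethylspiro[5.5]undeca-1,9-dien-3-ol
Conditions: i-Bu2AlH (1.2 equiv), CH2Cl2, −78 °C; Rochelle salt
Reagents that add atoms: none
Why: 1,2-Reduction of the enone: with bromine equatorial, the axial C5 methyl lies on the bromine face and blocks axial delivery to C3, so hydride enters from the opposite face and the new hydroxyl ends up pseudoaxial and cis to bromine. C–Br bonds are inert at −78 °C.

Step 12
Reactants: 17 (3R,4S,6S)-4,10-dibromo-1,5,5,9-tetramethylspiro[5.5]undeca-1,9-dien-3-ol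
Product: 18 (3S,4S,6S)-4,10-dibromo-1,5,5,9-tetramethylspiro[5.5]undeca-1,9-dien-3-yl 4-nitrobenzoate
Conditions: 4-nitrobenzoic acid, PPh3, DIAD, THF, 0 °C to rt
Reagents that add atoms: 4-nitrobenzoic acid, O=C(O)c1ccc(cc1)[N+](=O)[O-]
Why: Mitsunobu reaction: the pseudoaxial allylic oxyphosphonium group is displaced with inversion by the carboxylate from the open opposite face, placing oxygen trans to bromine. SN2' attack at C1 is shut off because C1 is fully substituted and next to quaternary C6.

Step 13
Reactants: 18 (3S,4S,6S)-4,10-dibromo-1,5,5,9-tetramethylspiro[5.5]undeca-1,9-dien-3-yl 4-nitrobenzoate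
Product: 19 (3S,4S,6S)-4,10-dibromo-1,5,5,9-tetramethylspiro[5.5]undeca-1,9-dien-3-ol
Conditions: i-Bu2AlH (2.5 equiv), CH2Cl2, −78 °C; Rochelle salt
Reagents that add atoms: none
Why: Reductive ester cleavage releases the alcohol as an aluminium alkoxide, which, unlike a free alkoxide in basic methanolysis, should not displace the neighbouring trans bromide to form an epoxide. The nitro group and both C–Br bonds are inert at this temperature.

Compound list

1 | 3-(4-methoxyphenyl)-3-methylbutanoic acid | COc1ccc(cc1)C(C)(C)CC(=O)O | starting material
2 | 3-(4-methoxycyclohexa-1,4-dien-1-yl)-3-methylbutanoic acid | COC1=CCC(=CC1)C(C)(C)CC(=O)O | intermediate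
3 | 1-(imidazol-1-yl)-3-(4-methoxycyclohexa-1,4-dien-1-yl)-3-methylbutan-1-one (formed in situ) | COC1=CCC(=CC1)C(C)(C)CC(=O)n1ccnc1 | intermediate
4 | N-methoxy-3-(4-methoxycyclohexa-1,4-dien-1-yl)-N,3-dimethylbutanamide | COC1=CCC(=CC1)C(C)(C)CC(=O)N(C)OC | intermediate
5 | 1-propynylmagnesium bromide | CC#C[Mg]Br | starting material
6 | 6-(4-methoxycyclohexa-1,4-dien-1-yl)-6-methylhept-2-yn-4-one | CC#CC(=O)CC(C)(C)C1=CCC(OC)=CC1 | intermediate
7 | (Z)-2-iodo-6-(4-methoxycyclohexa-1,4-dien-1-yl)-6-methylhept-2-en-4-one | C/C(I)=C/C(=O)CC(C)(C)C1=CCC(OC)=CC1 | intermediate
8 | (6S)-9-methoxy-1,5,5-trimethylspiro[5.5]undeca-1,7,9-trien-3-one | CC1=CC(=O)CC(C)(C)[C@]12C=CC(OC)=CC2 | intermediate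
9 | (6S)-10-bromo-1,5,5-trimethylspiro[5.5]undeca-1,7-diene-3,9-dione (C10 epimer mixture) | CC1=CC(=O)CC(C)(C)[C@]12C=CC(=O)C(Br)C2 | intermediate
10 | potassium (6S)-10-bromo-1,5,5-trimethyl-3-oxospiro[5.5]undeca-1,7,9-trien-9-olate (formed in situ) | CC1=CC(=O)CC(C)(C)[C@]12C=CC([O-])=C(Br)C2.[K+] | intermediate
11 | (6S)-10-bromo-1,5,5-trimethyl-3-oxospiro[5.5]undeca-1,7,9-trien-9-yl trifluoromethanesulfonate | CC1=CC(=O)CC(C)(C)[C@]12C=CC(OS(=O)(=O)C(F)(F)F)=C(Br)C2 | intermediate
12 | (6S)-10-bromo-1,5,5,9-tetramethylspiro[5.5]undeca-1,7,9-trien-3-one | CC1=CC(=O)CC(C)(C)[C@]12C=CC(C)=C(Br)C2 | intermediate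
13 | (6R)-10-bromo-1,5,5,9-tetramethylspiro[5.5]undeca-1,9-dien-3-one | CC1=CC(=O)CC(C)(C)[C@]12CCC(C)=C(Br)C2 | intermediate
14 | {[(6S)-10-bromo-1,5,5,9-tetramethylspiro[5.5]undeca-1,3,9-trien-3-yl]oxy}trimethylsilane (formed in situ) | CC1=CC(O[Si](C)(C)C)=CC(C)(C)[C@]12CCC(C)=C(Br)C2 | intermediate
15 | (4R,6S)-4,10-dibromo-1,5,5,9-tetramethylspiro[5.5]undeca-1,9-dien-3-one (formed in situ) | CC1=CC(=O)[C@H](Br)C(C)(C)[C@]12CCC(C)=C(Br)C2 | intermediate
16 | (4S,6S)-4,10-dibromo-1,5,5,9-tetramethylspiro[5.5]undeca-1,9-dien-3-one | CC1=CC(=O)[C@@H](Br)C(C)(C)[C@]12CCC(C)=C(Br)C2 | intermediate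
17 | (3R,4S,6S)-4,10-dibromo-1,5,5,9-tetramethylspiro[5.5]undeca-1,9-dien-3-ol | CC1=C[C@@H](O)[C@@H](Br)C(C)(C)[C@]12CCC(C)=C(Br)C2 | intermediate
18 | (3S,4S,6S)-4,10-dibromo-1,5,5,9-tetramethylspiro[5.5]undeca-1,9-dien-3-yl 4-nitrobenzoate | CC1=C[C@H](OC(=O)c3ccc(cc3)[N+](=O)[O-])[C@@H](Br)C(C)(C)[C@]12CCC(C)=C(Br)C2 | intermediate
19 | (3S,4S,6S)-4,10-dibromo-1,5,5,9-tetramethylspiro[5.5]undeca-1,9-dien-3-ol | CC1=C[C@H](O)[C@@H](Br)C(C)(C)[C@]12CCC(C)=C(Br)C2 | target

Total step count: 13. Longest linear sequence: 13 steps (1 to 19).

Least certain steps

Step 5 (key step). Most likely failure: weak discrimination between the two faces of the C6=C7 bond, because they differ only through the remote tether, together with hydrogen transfer from the doubly allylic CH2 groups that would aromatise the diene and reduce the C–I bond. Fallback: enantiocontrol is moved from catalysis to resolution. The route is followed to 17 with material of whatever enantiomeric purity step 5 delivers. The fallback sets out from 17, which is esterified under the conditions of step 12 with (2S)-2-methoxy-2-phenylacetic acid to give (3S,4S,6S)-4,10-dibromo-1,5,5,9-tetramethylspiro[5.5]undeca-1,9-dien-3-yl (2S)-2-methoxy-2-phenylacetate F1. The minor enantiomer gives the diastereomer (3R,4R,6R)-4,10-dibromo-1,5,5,9-tetramethylspiro[5.5]undeca-1,9-dien-3-yl (2S)-2-methoxy-2-phenylacetate F2. The two are separated by chromatography or crystallisation, and F1 is cleaved with i-Bu2AlH as in step 13, returning to the route at 19.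

Step 10. Most likely failure: too small a thermodynamic preference between the C4 epimers, because the arms of ring B that make C6 stereogenic differ only at C9/C10, so equilibration stalls at a mixture. Fallback: separation with recycling instead of stereocontrol. It sets out from the mixture of 15 and 16, which is reduced as in step 11. 17 is separated from the bromohydrin of the other series, (4R,6S)-4,10-dibromo-1,5,5,9-tetramethylspiro[5.5]undeca-1,9-dien-3-ol F3. F3 is oxidised back to 15 with Dess–Martin periodinane and 15 is again treated with DBU. The fallback returns to the route at 17.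

Step 4. Most likely failure: acid-mediated hydrolysis or double-bond migration of the enol ether while HI adds to the ynone. Fallback: the leaving group is changed so that no Brønsted acid is needed. It sets out from 4: excess lithium enolate of acetone (LiN(SiMe3)2, acetone, THF, −78 °C) gives 6-(4-methoxycyclohexa-1,4-dien-1-yl)-6-methylheptane-2,4-dione F4. Deprotonation with LiN(SiMe3)2 to the chelated enolate and O-sulfonylation with PhNTf2 at the less hindered acetyl oxygen gives (Z)-6-(4-methoxycyclohexa-1,4-dien-1-yl)-6-methyl-4-oxohept-2-en-2-yl trifluoromethanesulfonate F5. F5 is cyclised with Pd2(dba)3, BINAP (enantiomer as required for the 6S product) and K2CO3 without silver, since a triflate enters the cationic pathway by itself, and the fallback returns to the route at 8.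

Step 12. Most likely failure: elimination across C3–C4, because the axial oxyphosphonium group has an anti-periplanar C4 hydrogen acidified by bromine, or ionisation to the allyl cation with loss of stereochemical fidelity. Fallback: steps 11 to 13 are replaced by a reagent-controlled reduction. It sets out from 16, which is reduced with catecholborane and 1-methyl-3,3-diphenyltetrahydro-1H,3H-pyrrolo[1,2-c][1,3,2]oxazaborole in toluene at −78 °C (Corey–Bakshi–Shibata reduction). The alkenyl arm is taken as the larger group, and this catalyst is used as the enantiomer that delivers hydride to the C3 face syn to bromine. The fallback comes back to the route at 19.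

Step 9. Most likely failure: stalling at the neopentyl-flanked C7=C8 bond, or over-reduction of the ring A enone when excess diimide is forced. Fallback: the alkene is removed earlier by conjugate reduction. It sets out from 9: [(Ph3P)CuH]6 in toluene at rt reduces the β-monosubstituted ring B enone in preference to the β,β-disubstituted ring A enone and gives (6R)-10-bromo-1,5,5-trimethylspiro[5.5]undec-1-ene-3,9-dione F6. KN(SiMe3)2 and PhNTf2, with the ketone kept in slight excess so that the more stable bromine-bearing enolate is trapped, give (6R)-10-bromo-1,5,5-trimethyl-3-oxospiro[5.5]undeca-1,9-dien-9-yl trifluoromethanesulfonate F7. Negishi methylation as in step 8 then returns to the route at 13.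

Further compounds

F1 | step 5 | (3S,4S,6S)-4,10-dibromo-1,5,5,9-tetramethylspiro[5.5]undeca-1,9-dien-3-yl (2S)-2-methoxy-2-phenylacetate | CC1=C[C@H](OC(=O)[C@@H](OC)c3ccccc3)[C@@H](Br)C(C)(C)[C@]12CCC(C)=C(Br)C2
F2 | step 5 | (3R,4R,6R)-4,10-dibromo-1,5,5,9-tetramethylspiro[5.5]undeca-1,9-dien-3-yl (2S)-2-methoxy-2-phenylacetate | CC1=C[C@@H](OC(=O)[C@@H](OC)c3ccccc3)[C@H](Br)C(C)(C)[C@@]12CCC(C)=C(Br)C2
F3 | step 10 | (4R,6S)-4,10-dibromo-1,5,5,9-tetramethylspiro[5.5]undeca-1,9-dien-3-ol (C3 epimers) | CC1=CC(O)[C@H](Br)C(C)(C)[C@]12CCC(C)=C(Br)C2
F4 | step 4 | 6-(4-methoxycyclohexa-1,4-dien-1-yl)-6-methylheptane-2,4-dione | CC(=O)CC(=O)CC(C)(C)C1=CCC(OC)=CC1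
F5 | step 4 | (Z)-6-(4-methoxycyclohexa-1,4-dien-1-yl)-6-methyl-4-oxohept-2-en-2-yl trifluoromethanesulfonate | C/C(OS(=O)(=O)C(F)(F)F)=C/C(=O)CC(C)(C)C1=CCC(OC)=CC1
F0 | step 12 | none | none
F6 | step 9 | (6R)-10-bromo-1,5,5-trimethylspiro[5.5]undec-1-ene-3,9-dione (C10 epimer mixture) | CC1=CC(=O)CC(C)(C)[C@]12CCC(=O)C(Br)C2
F7 | step 9 | (6R)-10-bromo-1,5,5-trimethyl-3-oxospiro[5.5]undeca-1,9-dien-9-yl trifluoromethanesulfonate | CC1=CC(=O)CC(C)(C)[C@]12CCC(OS(=O)(=O)C(F)(F)F)=C(Br)C2
A1 | alternative 1 | (E)-1-bromo-2-methyl-5-(6-methylhept-5-en-2-ylidene)cyclohex-1-ene | BrC1=C(C)CC/C(=C(/C)CCC=C(C)C)C1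
A2 | alternative 1 | (4R,6S)-4,10-dibromo-1,5,5,9-tetramethylspiro[5.5]undeca-1,9-diene | CC1=CC[C@@H](Br)C(C)(C)[C@]12CCC(C)=C(Br)C2
A3 | alternative 2 | (5R)-2,6,6,10-tetramethylspiro[4.5]deca-1,9-dien-8-one | CC1=CC(=O)CC(C)(C)[C@]12CCC(C)=C2
A4 | alternative 2 | (6R,11R)-10,11-dibromo-1,5,5,9-tetramethylspiro[5.5]undeca-1,9-dien-3-one | CC1=CC(=O)CC(C)(C)[C@]12CCC(C)=C(Br)[C@@H]2Br
A5 | alternative 3 | 4-(2,6,6-trimethylcyclohex-1-en-1-yl)butan-2-one (dihydro-β-ionone) | CC(=O)CCC1=C(C)CCCC1(C)C
A6 | alternative 3 | 2-bromo-3-methyl-5-(2,6,6-trimethylcyclohex-1-en-1-yl)pent-1-en-3-ol (racemic) | C=C(Br)C(C)(O)CCC1=C(C)CCCC1(C)C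
A7 | alternative 3 | (6R)-10-bromo-1,5,5,9-tetramethylspiro[5.5]undeca-1,9-diene | CC1=CCCC(C)(C)[C@]12CCC(C)=C(Br)C2
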